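**Plan**
- Retrosynthetic cuts: first the C7–alkenyl bond (Suzuki–Miyaura), then O1–C2 and C2–aryl (acid closure of a benzylic alcohol made by aryl Grignard addition), then O4–C3 and O1–C2 of a lactol (amine-catalysed [4+2] of propanal with an ortho-quinone).
- Enabling feature, in benzodioxane numbering (O1, C2 aryl, C3 methyl, O4, C5 methoxy, C7 chain): O1–C2–C3–O4 is a two-carbon bridge between the two oxygens of ring A. C3 is the α-carbon and C2 the carbonyl carbon of propanal, and O1 and O4 are the carbonyl oxygens of a dearomatised ring A (5-bromo-3-methoxy-ortho-benzoquinone).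
- Forward order: bromo-ortho-vanillin gives the catechol and then the quinone; the dioxane ring closes first as a lactol on ring A; the lactol is opened by the aryl Grignard reagent and reclosed under acid to the trans ring; the hydroxypropenyl chain is joined last at the C7 bromide and desilylated.
- Stereochemistry: C3 (R) comes from the (R)-diarylprolinol silyl ether catalyst; C2 (R) follows from C3 by thermodynamic trans closure; the E-alkene comes from the (E)-alkenylboronate.

Key step: step 3

Remarks on the chemistry:
- Lactol 6 is an interconverting pair of anomers and alcohol 9 a pair of carbinol epimers; each pair converges in the following step, so one anomer is drawn and the carbinol centre is left undefined.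
- Species bound to a substoichiometric catalyst (the enamine and the N,O-aminal in step 3, the organopalladium species in step 6) are turnover states of that catalyst; they are described in the Why lines and carry no compound numbers.
- The benzodioxane numbering of the plan is used for all bicyclic compounds.

**Step 1**
Reactants: 1 5-bromo-2-hydroxy-3-methoxybenzaldehyde
Product: 3 5-bromo-3-methoxybenzene-1,2-diol, via 5-bromo-2-hydroxy-3-methoxyphenyl formate 2 (not isolated)
Conditions: H2O2 (30% aq), NaOH (aq), 0 °C → rt, N2; then HCl (aq)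
Reagents that add atoms: hydrogen peroxide, OO
Why: Dakin oxidation, in which hydroperoxide adds to the aldehyde, the electron-rich ortho-hydroxyaryl group migrates to oxygen and formate 2 is saponified in the same pot; this is standard for ortho-vanillin-type aldehydes and leaves the aryl bromide untouched.

**Step 2**
Reactants: 3 5-bromo-3-methoxybenzene-1,2-diol
Product: 4 5-bromo-3-methoxycyclohexa-3,5-diene-1,2-dione
Conditions: Ag2O, Na2SO4, CH2Cl2, 0 °C, dark; filtered through Celite and used at once as a cold solution
Reagents that add atoms: none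
Why: Dehydrogenation of a catechol to its ortho-quinone with Ag2O is a classical two-electron oxidation, and filtration removes oxidant and drying agent so that the sensitive quinone reaches step 3 as a neutral, reagent-free solution.

**Step 3**
Reactants: 4 5-bromo-3-methoxycyclohexa-3,5-diene-1,2-dione; 5 propanal
Product: 6 (2S,3R)-7-bromo-5-methoxy-3-methyl-2,3-dihydro-1,4-benzodioxin-2-ol
Conditions: 5 (3 equiv), (R)-2-[diphenyl(trimethylsilyloxy)methyl]pyrrolidine (20 mol %), CH2Cl2, −40 °C, slow addition of 4; then THF/pH 7 buffer, 0 °C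
Reagents that add atoms: water, O
Why: The amine condenses with 5 to an E-enamine whose α-carbon bonds to the oxygen of the C2 carbonyl of 4 (the carbonyl flanked by the methoxy-bearing carbon), the phenoxide released at the C1 oxygen adds to the iminium carbon, and water then cleaves the resulting N,O-aminal to lactol 6 and frees the amine, a stepwise polar [4+2] in which the O=C–C=O unit of 4 is the heterodiene and the return of ring A to aromaticity is the driving force. The closest known reaction type is the amine-catalysed inverse-electron-demand hetero-Diels–Alder reaction of aldehyde enamines with ortho-quinones, which delivers 2-hydroxy-2,3-dihydro-1,4-benzodioxines. The one ring formed, the dioxane ring, closes 6-exo-trig by attack of the phenoxide oxygen on the iminium carbon, whose C=N+ bond lies outside the new ring. C3 is set by the catalyst, whose diphenyl(trimethylsilyloxy)methyl group blocks one face of the s-trans E-enamine so that oxygen arrives on the open face and the (R)-pyrrolidine gives 3R, while the anomeric C2 is left uncontrolled because step 4 removes it. The step needs the two quinone oxygens to be told apart and attack at oxygen to outrun Michael-type attack on ring carbons: the methoxy group makes the C1 carbonyl a doubly vinylogous ester and leaves the cross-conjugated C2 carbonyl as the electrophilic end, and slow addition of 4 to the amine premixed with excess 5 keeps the amine tied up as enamine and the quinone concentration low. The bromine at C5 of 4 (C7 of 6) is a bystander and is kept as the handle for the side chain.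

**Step 4**
Reactants: 6 (2S,3R)-7-bromo-5-methoxy-3-methyl-2,3-dihydro-1,4-benzodioxin-2-ol; 7 5-bromo-1,2,3-trimethoxybenzene
Product: 9 (2R)-2-(4-bromo-2-hydroxy-6-methoxyphenoxy)-1-(3,4,5-trimethoxyphenyl)propan-1-ol (both C1 epimers), via 3,4,5-trimethoxyphenylmagnesium bromide 8 (not isolated)
Conditions: 7, Mg, THF, 50 °C; then 6, THF, −40 → 0 °C (3 equiv of 8); sat. aq NH4Cl
Reagents that add atoms: none
Why: Grignard addition to a lactol, in which the first equivalent of 8 deprotonates the hemiacetal, the magnesium salt opens to the α-aryloxy aldehyde bearing a magnesium phenoxide, and a second equivalent adds to the carbonyl faster than it enolises at low temperature; the carbinol configuration is left open because step 5 erases it.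

**Step 5**
Reactants: 9 (2R)-2-(4-bromo-2-hydroxy-6-methoxyphenoxy)-1-(3,4,5-trimethoxyphenyl)propan-1-ol
Product: 10 (2R,3R)-7-bromo-5-methoxy-3-methyl-2-(3,4,5-trimethoxyphenyl)-2,3-dihydro-1,4-benzodioxine
Conditions: p-toluenesulfonic acid monohydrate (10 mol %), toluene, 60 °C
Reagents that add atoms: none
Why: Acid-promoted dehydrative etherification (SN1), in which the benzylic cation stabilised by the para-methoxy group is captured by the ortho-phenol to close the six-membered ring, and reversible ionisation of the benzylic C2–O1 bond should funnel both epimers to the trans isomer with aryl and methyl pseudo-equatorial, so that C2 (R) is set under thermodynamic control by the untouched C3 (R) centre.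

**Step 6**
Reactants: 10 (2R,3R)-7-bromo-5-methoxy-3-methyl-2-(3,4,5-trimethoxyphenyl)-2,3-dihydro-1,4-benzodioxine; 11 (E)-tert-butyldimethyl{[3-(4,4,5,5-tetramethyl-1,3,2-dioxaborolan-2-yl)prop-2-en-1-yl]oxy}silane
Product: 12 tert-butyl{[(E)-3-[(2R,3R)-5-methoxy-3-methyl-2-(3,4,5-trimethoxyphenyl)-2,3-dihydro-1,4-benzodioxin-7-yl]prop-2-en-1-yl]oxy}dimethylsilane
Conditions: Pd(dppf)Cl2 (5 mol %), K2CO3, 1,4-dioxane/H2O, 85 °C
Reagents that add atoms: none
Why: Suzuki–Miyaura cross-coupling of an aryl bromide with an (E)-alkenyl pinacol boronate proceeds with retention of alkene geometry, and the silyl ether, the aryl methyl ethers and the benzylic ether are stable to aqueous carbonate.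

**Step 7**
Reactants: 12 tert-butyl{[(E)-3-[(2R,3R)-5-methoxy-3-methyl-2-(3,4,5-trimethoxyphenyl)-2,3-dihydro-1,4-benzodioxin-7-yl]prop-2-en-1-yl]oxy}dimethylsilane
Product: 13 (E)-3-[(2R,3R)-5-methoxy-3-methyl-2-(3,4,5-trimethoxyphenyl)-2,3-dihydro-1,4-benzodioxin-7-yl]prop-2-en-1-ol
Conditions: Bu4NF, THF, 0 °C → rt
Reagents that add atoms: none
Why: Fluoride-mediated cleavage of a primary tert-butyldimethylsilyl ether runs without acid and so avoids ionisation of the electron-rich cinnamyl alcohol and of the benzylic C2–O1 bond.

**Compound list**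
1 | 5-bromo-2-hydroxy-3-methoxybenzaldehyde | COc1cc(Br)cc(C=O)c1O | starting material
2 | 5-bromo-2-hydroxy-3-methoxyphenyl formate | COc1cc(Br)cc(OC=O)c1O | intermediate
3 | 5-bromo-3-methoxybenzene-1,2-diol | COc1cc(Br)cc(O)c1O | intermediate
4 | 5-bromo-3-methoxycyclohexa-3,5-diene-1,2-dione | COC1=CC(Br)=CC(=O)C1=O | intermediate
5 | propanal | CCC=O | starting material
6 | (2S,3R)-7-bromo-5-methoxy-3-methyl-2,3-dihydro-1,4-benzodioxin-2-ol (one anomer drawn; the anomers interconvert) | O[C@H]1Oc2cc(Br)cc(OC)c2O[C@@H]1C | intermediate
7 | 5-bromo-1,2,3-trimethoxybenzene | COc1cc(Br)cc(OC)c1OC | starting material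
8 | 3,4,5-trimethoxyphenylmagnesium bromide | COc1cc([Mg]Br)cc(OC)c1OC | intermediate
9 | (2R)-2-(4-bromo-2-hydroxy-6-methoxyphenoxy)-1-(3,4,5-trimethoxyphenyl)propan-1-ol (both C1 epimers) | C[C@@H](Oc1c(O)cc(Br)cc1OC)C(O)c1cc(OC)c(OC)c(OC)c1 | intermediate
10 | (2R,3R)-7-bromo-5-methoxy-3-methyl-2-(3,4,5-trimethoxyphenyl)-2,3-dihydro-1,4-benzodioxine | COc1cc([C@H]2Oc3cc(Br)cc(OC)c3O[C@@H]2C)cc(OC)c1OC | intermediate
11 | (E)-tert-butyldimethyl{[3-(4,4,5,5-tetramethyl-1,3,2-dioxaborolan-2-yl)prop-2-en-1-yl]oxy}silane | CC(C)(C)[Si](C)(C)OC/C=C/B1OC(C)(C)C(C)(C)O1 | starting material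
12 | tert-butyl{[(E)-3-[(2R,3R)-5-methoxy-3-methyl-2-(3,4,5-trimethoxyphenyl)-2,3-dihydro-1,4-benzodioxin-7-yl]prop-2-en-1-yl]oxy}dimethylsilane | COc1cc([C@H]2Oc3cc(/C=C/CO[Si](C)(C)C(C)(C)C)cc(OC)c3O[C@@H]2C)cc(OC)c1OC | intermediate
13 | (E)-3-[(2R,3R)-5-methoxy-3-methyl-2-(3,4,5-trimethoxyphenyl)-2,3-dihydro-1,4-benzodioxin-7-yl]prop-2-en-1-ol (CNP0314511.1) | COc1cc([C@H]2Oc3cc(/C=C/CO)cc(OC)c3O[C@@H]2C)cc(OC)c1OC | target

**Step count**
Total: 7 steps. Longest linear sequence: 7 steps (1 → 3 → 4 → 6 → 9 → 10 → 12 → 13); 5, 7 and 11 enter as commercial fragments.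

**Steps most likely to fail**

Step 3. The enamine or the free amine may attack ring carbons of the quinone instead of oxygen, the two quinone oxygens may not be differentiated, or face selection may be poor. The fallback sets out from 1 and fixes both regiochemistry and C3 by known chemistry. Mitsunobu etherification of 1 with ethyl (S)-lactate (PPh3, diisopropyl azodicarboxylate, THF) should give, with inversion, ethyl (2R)-2-(4-bromo-2-formyl-6-methoxyphenoxy)propanoate F1. Baeyer–Villiger oxidation (mCPBA, CH2Cl2) should give ethyl (2R)-2-[4-bromo-2-(formyloxy)-6-methoxyphenoxy]propanoate F2. p-Toluenesulfonic acid in ethanol should cleave the formate to ethyl (2R)-2-(4-bromo-2-hydroxy-6-methoxyphenoxy)propanoate F3, which on warming in toluene with the same acid should lactonise to (3R)-7-bromo-5-methoxy-3-methyl-1,4-benzodioxin-2(3H)-one F4. Reduction with iBu2AlH (1 equiv, CH2Cl2, −78 °C) returns to the route at 6.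

Step 4. The open-chain α-aryloxy aldehyde may enolise under the basic reagent and lose configurational purity at C3, or the magnesium lactolate may open incompletely. The fallback sets out from 6 and changes the oxidation level of the electrophile. Ag2CO3 on Celite (toluene, 80 °C) should oxidise the lactol to (3R)-7-bromo-5-methoxy-3-methyl-1,4-benzodioxin-2(3H)-one F4. N,O-dimethylhydroxylamine hydrochloride with iPrMgCl (THF, −20 °C) should open it to (2R)-2-(4-bromo-2-hydroxy-6-methoxyphenoxy)-N-methoxy-N-methylpropanamide F5. Acylation of 8 (3 equiv, THF, 0 °C) should stop at (2R)-2-(4-bromo-2-hydroxy-6-methoxyphenoxy)-1-(3,4,5-trimethoxyphenyl)propan-1-one F6, and NaBH4 (MeOH, 0 °C) returns to the route at 9.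

Step 5. The benzylic cation may undergo hydride shift or elimination towards the aryloxy-bearing carbon, or equilibration may stop short and leave cis isomer. The fallback sets out from 6, by-passes 9 and forms the C2–aryl bond on the closed ring. SOCl2 with a trace of N,N-dimethylformamide (CH2Cl2, 0 °C) should convert the lactol into the α-chloro ether (3R)-7-bromo-2-chloro-5-methoxy-3-methyl-2,3-dihydro-1,4-benzodioxine F7. Substitution with 8 (THF, −78 → 0 °C), the classical reaction of α-halo ethers with aryl Grignard reagents, should bring the aryl group in anti to the C3 methyl and returns to the route at 10.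

**Further compounds**
F1 | step 3 | ethyl (2R)-2-(4-bromo-2-formyl-6-methoxyphenoxy)propanoate | CCOC(=O)[C@@H](C)Oc1c(C=O)cc(Br)cc1OC
F2 | step 3 | ethyl (2R)-2-[4-bromo-2-(formyloxy)-6-methoxyphenoxy]propanoate | CCOC(=O)[C@@H](C)Oc1c(OC=O)cc(Br)cc1OC
F3 | step 3 | ethyl (2R)-2-(4-bromo-2-hydroxy-6-methoxyphenoxy)propanoate | CCOC(=O)[C@@H](C)Oc1c(O)cc(Br)cc1OC
F4 | step 3 | (3R)-7-bromo-5-methoxy-3-methyl-1,4-benzodioxin-2(3H)-one | C[C@H]1Oc2c(OC)cc(Br)cc2OC1=O
F5 | step 4 | (2R)-2-(4-bromo-2-hydroxy-6-methoxyphenoxy)-N-methoxy-N-methylpropanamide | CON(C)C(=O)[C@@H](C)Oc1c(O)cc(Br)cc1OC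
F6 | step 4 | (2R)-2-(4-bromo-2-hydroxy-6-methoxyphenoxy)-1-(3,4,5-trimethoxyphenyl)propan-1-one | COc1cc(C(=O)[C@@H](C)Oc2c(O)cc(Br)cc2OC)cc(OC)c1OC
F7 | step 5 | (3R)-7-bromo-2-chloro-5-methoxy-3-methyl-2,3-dihydro-1,4-benzodioxine (anomeric mixture) | ClC1Oc2cc(Br)cc(OC)c2O[C@@H]1C
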